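**Retrosynthetic overview**

1. Locants: ring B is C1(CH3)–C2–C3–C4–C4a–C8a; ring A is C4a–C5(H)–C6(CO2H)–C7(OH)–C8(OH)–C8a; the side chain on C4 is C11(C18H2OAc)–C12–C13–C14–C15(CH3)–C16H2OH. The strategy rests on ring A: C8, C7 and C6 carry O, O and CO2H in a row, C5 is a bare CH and C4a/C8a are the fusion atoms. This is the pattern of a 2-alkyl-3,4-dioxythiophene-5-carboxylate (C8a, C8, C7, C6) that has taken up a two-carbon alkyne (C4a, C5) and lost its sulfur.
2. Key disconnection: C4a–C8a and C5–C6. Rings B and A form together by intramolecular [4+2] addition of a thiophene 1,1-dioxide to the ethynyl group on C4, followed by loss of SO2.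
3. The sulfone comes from the thienyl alkynyl acetate by oxidation at sulfur. The C4 alkyne and the free C18–OH both come from a γ-lactol by Ohira–Bestmann homologation. The trans-lactone comes from alkylation of a β-substituted butyrolactone (C3–C4 bond, sets C4).
4. Thienyl iodide: 3,4-dimethoxythiophene, benzyl ether exchange, tert-butyl ester, aldehyde, enethioate, copper-catalysed conjugate methylation (C1). Lactone: Evans allylation (C15), B-alkyl Suzuki–Miyaura coupling with 4-bromofuranone, copper hydride conjugate reduction (C11).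
5. Ring order: the thiophene (sacrificial, present from the start), the butyrolactone (temporary), then rings B and A in one step. Cleavage of the tert-butyl ester and one hydrogenolysis finish the synthesis.

Key step: step 18

Assumption: the thioester ylide of step 4 is taken as a purchasable stabilised ylide, and the ligand enantiomers named in steps 5 and 12 are assigned by analogy with these two reaction classes; if either substrate responds the other way, the antipodal ligand is used and nothing else changes.

Abbreviation in names: Th = 3,4-bis(benzyloxy)-5-(tert-butoxycarbonyl)thiophen-2-yl. SMILES are always written in full.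

**Route**

Step 1
Reactants: 1 3,4-dimethoxythiophene; 2 benzyl alcohol
Product: 3 3,4-bis(benzyloxy)thiophene
Conditions: BnOH (4 equiv), p-TsOH·H2O (10 mol %), PhMe, 100 °C, MeOH distilled off
Reagents that add atoms: benzyl alcohol (second equivalent), OCc1ccccc1
Why: Acid-catalysed transetherification of the electron-rich 3,4-dialkoxythiophene (C-protonation, addition of benzyl alcohol, loss of methanol) takes place once at each methoxy group, so two molecules of benzyl alcohol are consumed, and removal of methanol drives it to the bis-benzyl ether.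

Step 2
Reactants: 3 3,4-bis(benzyloxy)thiophene
Product: 5 tert-butyl 3,4-bis(benzyloxy)thiophene-2-carboxylate, via 2-lithio-3,4-bis(benzyloxy)thiophene 4 (not isolated)
Conditions: n-BuLi (1.05 equiv), THF, −78 °C; then added to Boc2O (1.3 equiv), −78 → 0 °C
Reagents that add atoms: di-tert-butyl dicarbonate, CC(C)(C)OC(=O)OC(=O)OC(C)(C)C
Why: Alkoxy-assisted α-lithiation of the thiophene and acylation of the aryllithium by Boc2O (inverse addition) give the tert-butyl ester, chosen because it later withstands methylmagnesium bromide, a lactone enolate, i-Bu2AlH at −78 °C and methoxide.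

Step 3
Reactants: 5 tert-butyl 3,4-bis(benzyloxy)thiophene-2-carboxylate
Product: 7 tert-butyl 3,4-bis(benzyloxy)-5-formylthiophene-2-carboxylate, via 5-chloromagnesio thiophene ester 6 (not isolated)
Conditions: TMPMgCl·LiCl (1.2 equiv), THF, −20 °C; then DMF (3 equiv), −20 °C → rt; aq. NH4Cl
Reagents that add atoms: N,N-dimethylformamide, CN(C)C=O
Why: Directed magnesiation of the only remaining ring C–H (α to sulfur, ortho to a benzyloxy group) by the hindered amide base, which leaves the tert-butyl ester alone, is followed by formylation with DMF.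

Step 4
Reactants: 7 tert-butyl 3,4-bis(benzyloxy)-5-formylthiophene-2-carboxylate; 8 S-ethyl (triphenylphosphoranylidene)thioacetate
Product: 9 S-ethyl (E)-3-Th-prop-2-enethioate
Conditions: 8 (1.3 equiv), PhMe, 80 °C
Reagents that add atoms: none
Why: Wittig olefination with a stabilised acylmethylene ylide should give the (E)-enethioate, the acceptor class that accepts methylmagnesium bromide under copper catalysis.

Step 5
Reactants: 9 S-ethyl (E)-3-Th-prop-2-enethioate
Product: 10 S-ethyl (R)-3-Th-butanethioate
Conditions: MeMgBr (1.5 equiv), CuI (3 mol %), (S)-Tol-BINAP (3.3 mol %), t-BuOMe, −70 °C; aq. NH4Cl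
Reagents that add atoms: methylmagnesium bromide, C[Mg]Br
Why: Copper-catalysed asymmetric conjugate addition of a Grignard reagent to an α,β-unsaturated thioester, in which the bisphosphine–copper complex delivers methyl to the Re face of the β-carbon and so sets C1 as R, while the thioester reacts at −70 °C far faster than the hindered tert-butyl ester.

Step 6
Reactants: 10 S-ethyl (R)-3-Th-butanethioate
Product: 11 (R)-3-Th-butan-1-ol
Conditions: LiBH4 (2 equiv), THF, 0 °C → rt
Reagents that add atoms: none
Why: Hydride reduction of the thioester, a better acyl donor than an oxo ester, gives the primary alcohol chemoselectively over the donor-conjugated tert-butyl ester, and C1 is not enolisable.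

Step 7
Reactants: 11 (R)-3-Th-butan-1-ol
Product: 12 (R)-1-iodo-3-Th-butane
Conditions: I2, PPh3, imidazole, CH2Cl2, 0 °C → rt
Reagents that add atoms: iodine, II
Why: Appel-type iodination (alkoxyphosphonium formation, SN2 displacement by iodide) of the primary alcohol; the thiophene is fully substituted, so ring iodination cannot occur.

Step 8
Reactants: 13 (R)-4-benzyl-3-propionyloxazolidin-2-one
Product: 15 (R)-4-benzyl-3-[(S)-2-methylpent-4-enoyl]oxazolidin-2-one, via sodium (Z)-enolate 14 (not isolated)
Conditions: NaN(SiMe3)2 (1.1 equiv), THF, −78 °C; then allyl iodide (3 equiv), −78 → −45 °C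
Reagents that add atoms: allyl iodide, C=CCI
Why: Evans alkylation, in which the chelated (Z)-sodium enolate is allylated on the face opposite the benzyl group of the (R)-oxazolidinone, sets the methyl-bearing carbon (later C15) as S.

Step 9
Reactants: 15 (R)-4-benzyl-3-[(S)-2-methylpent-4-enoyl]oxazolidin-2-one
Product: 16 (S)-2-methylpent-4-en-1-ol
Conditions: LiBH4 (1.5 equiv), H2O (1.1 equiv), Et2O, 0 °C
Reagents that add atoms: none
Why: Reductive cleavage of the N-acyl oxazolidinone gives the primary alcohol without touching the α-stereocenter and returns the auxiliary.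

Step 10
Reactants: 16 (S)-2-methylpent-4-en-1-ol
Product: 17 benzyl (S)-2-methylpent-4-enyl ether
Conditions: NaH, BnBr, n-Bu4NI (cat.), THF/DMF, 0 °C → rt
Reagents that add atoms: benzyl bromide, BrCc1ccccc1
Why: Williamson ether synthesis; the O16 benzyl ether is stable to every later step and falls in the final hydrogenolysis together with the two aryl benzyl ethers.

Step 11
Reactants: 17 benzyl (S)-2-methylpent-4-enyl ether; 18 4-bromofuran-2(5H)-one
Product: 20 4-[(S)-5-(benzyloxy)-4-methylpentyl]furan-2(5H)-one, via B-alkyl-9-borabicyclononane 19 (not isolated)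
Conditions: 9-BBN-H (1.2 equiv), THF, 0 °C → rt; then 18, Pd(dppf)Cl2 (5 mol %), AsPh3 (5 mol %), aq. K3PO4 (3 equiv), DMF, rt → 40 °C
Reagents that add atoms: none
Why: Anti-Markovnikov hydroboration of the terminal alkene and B-alkyl Suzuki–Miyaura coupling with the β-bromo enoate (fast oxidative addition of the vinylogous acyl bromide to zerovalent palladium) join C12 to C11 and give the β-substituted butenolide.

Step 12
Reactants: 20 4-[(S)-5-(benzyloxy)-4-methylpentyl]furan-2(5H)-one
Product: 21 (S)-4-[(S)-5-(benzyloxy)-4-methylpentyl]dihydrofuran-2(3H)-one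
Conditions: Cu(OAc)2·H2O (5 mol %), (R)-p-Tol-BINAP (5.5 mol %), (EtO)2MeSiH (3 equiv), t-BuOH (3 equiv), PhMe, 0 °C → rt
Reagents that add atoms: none
Why: Asymmetric copper hydride 1,4-reduction of a β-alkyl butenolide, in which the bisphosphine-ligated copper hydride adds to one face of C11 and t-BuOH protonates the copper enolate, sets C11 as S under catalyst control (C15 is too remote to interfere).

Step 13
Reactants: 21 (S)-4-[(S)-5-(benzyloxy)-4-methylpentyl]dihydrofuran-2(3H)-one; 12 (R)-1-iodo-3-Th-butane
Product: 23 (3S,4S)-4-[(S)-5-(benzyloxy)-4-methylpentyl]-3-[(R)-3-Th-butyl]dihydrofuran-2(3H)-one, via lithium lactone enolate 22 (not isolated)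
Conditions: LiN(i-Pr)2 (1.05 equiv), THF, −78 °C; then 12 (0.9 equiv), HMPA (3 equiv), −78 → −30 °C
Reagents that add atoms: none
Why: Alkylation of the lithium enolate of a β-substituted γ-butyrolactone with a primary iodide forms the C3–C4 bond, the iodide approaching anti to the C11 side chain, which sets C4 as S (3,4-trans) by 1,2-substrate control.

Step 14
Reactants: 23 (3S,4S)-4-[(S)-5-(benzyloxy)-4-methylpentyl]-3-[(R)-3-Th-butyl]dihydrofuran-2(3H)-one
Product: 24 (3S,4S)-4-[(S)-5-(benzyloxy)-4-methylpentyl]-3-[(R)-3-Th-butyl]tetrahydrofuran-2-ol (anomers)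
Conditions: i-Bu2AlH (1.1 equiv), CH2Cl2, −78 °C; aq. KNaC4H4O6 (potassium sodium tartrate)
Reagents that add atoms: none
Why: Partial reduction of the γ-lactone with one equivalent of i-Bu2AlH at −78 °C stops at the aluminium hemiacetal, while the hindered tert-butyl ester, deactivated by the ring oxygens, should stay.

Step 15
Reactants: 24 (3S,4S)-4-[(S)-5-(benzyloxy)-4-methylpentyl]-3-[(R)-3-Th-butyl]tetrahydrofuran-2-ol; 25 dimethyl (1-diazo-2-oxopropyl)phosphonate
Product: 26 (2S,3S,6R)-2-[(S)-5-(benzyloxy)-4-methylpentyl]-3-ethynyl-6-Th-heptan-1-ol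
Conditions: 25 (2 equiv), K2CO3 (3 equiv), MeOH, 0 °C → rt
Reagents that add atoms: none
Why: Ohira–Bestmann (Seyferth–Gilbert) homologation on the open hydroxy-aldehyde form of the lactol (addition of the diazomethylphosphonate anion, loss of dimethyl phosphate and N2, 1,2-hydride shift of the alkylidene carbene) gives the C4a≡C5 alkyne and sets C18–OH free, the mild carbonate base leaving the α-stereocenter C4 in place.

Step 16
Reactants: 26 (2S,3S,6R)-2-[(S)-5-(benzyloxy)-4-methylpentyl]-3-ethynyl-6-Th-heptan-1-ol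
Product: 27 (2S,3S,6R)-2-[(S)-5-(benzyloxy)-4-methylpentyl]-3-ethynyl-6-Th-heptyl acetate
Conditions: Ac2O, pyridine, DMAP (cat.), CH2Cl2, 0 °C
Reagents that add atoms: acetic anhydride, CC(=O)OC(C)=O
Why: Nucleophile-catalysed acylation of the only free hydroxyl installs the C18 acetate of the target.

Step 17
Reactants: 27 (2S,3S,6R)-2-[(S)-5-(benzyloxy)-4-methylpentyl]-3-ethynyl-6-Th-heptyl acetate
Product: 28 thiophene 1,1-dioxide of 27 (sulfone diene C8a=C8–C7=C6 with the C4 ethynyl group four atoms away)
Conditions: dimethyldioxirane (3 equiv, acetone), CH2Cl2, −20 → 0 °C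
Reagents that add atoms: dimethyldioxirane, CC1(C)OO1
Why: Two successive electrophilic oxygen transfers from the dioxirane to sulfur (the second faster, because the S-oxide is no longer aromatic) should give the thiophene 1,1-dioxide under neutral conditions that spare the alkyne, acetate, tert-butyl ester and benzyl ethers, and full substitution keeps the diene from dimerising.

Step 18
Reactants: 28 thiophene 1,1-dioxide of 27
Product: 30 tert-butyl (5R,8S)-8-[(2S,6S)-1-acetoxy-7-(benzyloxy)-6-methylheptan-2-yl]-3,4-bis(benzyloxy)-5-methyl-5,6,7,8-tetrahydronaphthalene-2-carboxylate, via bridged sulfone cycloadduct 29 (not isolated)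
Conditions: PhMe (0.005 M), BHT (cat.), 110 °C, slow Ar purge (xylenes, 140 °C if conversion is slow)
Reagents that add atoms: none
Why: The sulfone is a non-aromatic, electron-poor cyclic diene (C8a=C8–C7=C6, its LUMO lowered by the SO2 bridge and the C6 ester) that adds in a concerted, suprafacial [4+2] to the tethered terminal alkyne (C4a≡C5), forming C4a–C8a and C5–C6 to give the 7-thiabicyclo[2.2.1]heptadiene 7,7-dioxide 29, which then loses SO2 in a cheletropic step driven by aromatisation. The closest known reaction type is the [4+2] addition of thiophene 1,1-dioxides to alkynes with extrusion of SO2, the sulfur counterpart of the 2-pyrone–alkyne arene synthesis. Ring B closes as the tether ring of a type 1 intramolecular Diels–Alder reaction (four atoms, C1 to C4, between the diene terminus C8a and C4a, hence a fused six-membered carbocycle), and ring A closes as the cycloadduct ring itself and becomes the benzene ring when the sulfur bridge leaves. No stereocenter is created, since the bridgeheads C8a and C6 of 29 end as arene carbons, and C1, C4, C11 and C15 are not touched under neutral heating. The selectivity needed is intramolecular addition over dimerisation of the diene and over a 1,5-hydrogen shift from C1; full substitution at C8a and C6, high dilution and the short tether (which allows only the fused mode, so C5–H must end next to C6) should secure it.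

Step 19
Reactants: 30 tert-butyl (5R,8S)-8-[(2S,6S)-1-acetoxy-7-(benzyloxy)-6-methylheptan-2-yl]-3,4-bis(benzyloxy)-5-methyl-5,6,7,8-tetrahydronaphthalene-2-carboxylate
Product: 31 (5R,8S)-8-[(2S,6S)-1-acetoxy-7-(benzyloxy)-6-methylheptan-2-yl]-3,4-bis(benzyloxy)-5-methyl-5,6,7,8-tetrahydronaphthalene-2-carboxylic acid
Conditions: CF3CO2H/CH2Cl2 (1:4), 0 °C → rt
Reagents that add atoms: none
Why: Acidolysis of the tert-butyl ester (protonation, loss of the tert-butyl cation as isobutene) frees the C6 acid while acetate and benzyl ethers are stable and no free hydroxyl is present that could be trifluoroacetylated.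

Step 20
Reactants: 31 (5R,8S)-8-[(2S,6S)-1-acetoxy-7-(benzyloxy)-6-methylheptan-2-yl]-3,4-bis(benzyloxy)-5-methyl-5,6,7,8-tetrahydronaphthalene-2-carboxylic acid
Product: 32 (5R,8S)-8-[(2S,6S)-1-acetoxy-7-hydroxy-6-methylheptan-2-yl]-3,4-dihydroxy-5-methyl-5,6,7,8-tetrahydronaphthalene-2-carboxylic acid (CNP0191669.1)
Conditions: H2 (1 atm), Pd/C (10 wt %), EtOAc/MeOH, rt
Reagents that add atoms: none
Why: Hydrogenolysis of the two aryl benzyl ethers and the primary alkyl benzyl ether releases the catechol and C16–OH without affecting the arene, the acetate or the four stereocenters, and the sulfur that could poison the catalyst has already left as SO2 in step 18.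

**Compound list**

1 | 3,4-dimethoxythiophene | COc1cscc1OC | starting material
2 | benzyl alcohol | OCc1ccccc1 | starting material
3 | 3,4-bis(benzyloxy)thiophene | c1scc(OCc2ccccc2)c1OCc1ccccc1 | intermediate
4 | 2-lithio-3,4-bis(benzyloxy)thiophene | [Li]c1scc(OCc2ccccc2)c1OCc1ccccc1 | intermediate
5 | tert-butyl 3,4-bis(benzyloxy)thiophene-2-carboxylate | CC(C)(C)OC(=O)c1scc(OCc2ccccc2)c1OCc1ccccc1 | intermediate
6 | [3,4-bis(benzyloxy)-5-(tert-butoxycarbonyl)thiophen-2-yl]magnesium chloride, LiCl complex | CC(C)(C)OC(=O)c1sc([Mg]Cl)c(OCc2ccccc2)c1OCc1ccccc1.[Li+].[Cl-] | intermediate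
7 | tert-butyl 3,4-bis(benzyloxy)-5-formylthiophene-2-carboxylate | CC(C)(C)OC(=O)c1sc(C=O)c(OCc2ccccc2)c1OCc1ccccc1 | intermediate
8 | S-ethyl (triphenylphosphoranylidene)thioacetate | CCSC(=O)C=P(c1ccccc1)(c1ccccc1)c1ccccc1 | starting material
9 | S-ethyl (E)-3-Th-prop-2-enethioate | CCSC(=O)/C=C/c1sc(C(=O)OC(C)(C)C)c(OCc2ccccc2)c1OCc1ccccc1 | intermediate
10 | S-ethyl (R)-3-Th-butanethioate (C1 R) | CCSC(=O)C[C@@H](C)c1sc(C(=O)OC(C)(C)C)c(OCc2ccccc2)c1OCc1ccccc1 | intermediate
11 | (R)-3-Th-butan-1-ol | OCC[C@@H](C)c1sc(C(=O)OC(C)(C)C)c(OCc2ccccc2)c1OCc1ccccc1 | intermediate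
12 | (R)-1-iodo-3-Th-butane | ICC[C@@H](C)c1sc(C(=O)OC(C)(C)C)c(OCc2ccccc2)c1OCc1ccccc1 | intermediate
13 | (R)-4-benzyl-3-propionyloxazolidin-2-one | CCC(=O)N1C(=O)OC[C@H]1Cc1ccccc1 | starting material
14 | sodium (Z)-enolate of 13 | C/C=C(\O[Na])N1C(=O)OC[C@H]1Cc1ccccc1 | intermediate
15 | (R)-4-benzyl-3-[(S)-2-methylpent-4-enoyl]oxazolidin-2-one | C=CC[C@H](C)C(=O)N1C(=O)OC[C@H]1Cc1ccccc1 | intermediate
16 | (S)-2-methylpent-4-en-1-ol | C=CC[C@H](C)CO | intermediate
17 | benzyl (S)-2-methylpent-4-enyl ether | C=CC[C@H](C)COCc1ccccc1 | intermediate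
18 | 4-bromofuran-2(5H)-one | O=C1C=C(Br)CO1 | starting material
19 | 9-[(S)-5-(benzyloxy)-4-methylpentyl]-9-borabicyclo[3.3.1]nonane | C(CC[C@H](C)COCc1ccccc1)B1C2CCCC1CCC2 | intermediate
20 | 4-[(S)-5-(benzyloxy)-4-methylpentyl]furan-2(5H)-one | O=C1C=C(CCC[C@H](C)COCc2ccccc2)CO1 | intermediate
21 | (S)-4-[(S)-5-(benzyloxy)-4-methylpentyl]dihydrofuran-2(3H)-one (C11 S, C15 S) | O=C1C[C@H](CCC[C@H](C)COCc2ccccc2)CO1 | intermediate
22 | lithium enolate of 21 | [Li]OC1=C[C@H](CCC[C@H](C)COCc2ccccc2)CO1 | intermediate
23 | (3S,4S)-4-[(S)-5-(benzyloxy)-4-methylpentyl]-3-[(R)-3-Th-butyl]dihydrofuran-2(3H)-one (trans; C1 R, C4 S, C11 S, C15 S) | O=C1OC[C@@H](CCC[C@H](C)COCc2ccccc2)[C@@H]1CC[C@@H](C)c1sc(C(=O)OC(C)(C)C)c(OCc2ccccc2)c1OCc1ccccc1 | intermediate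
24 | (3S,4S)-4-[(S)-5-(benzyloxy)-4-methylpentyl]-3-[(R)-3-Th-butyl]tetrahydrofuran-2-ol (anomeric mixture) | OC1OC[C@@H](CCC[C@H](C)COCc2ccccc2)[C@@H]1CC[C@@H](C)c1sc(C(=O)OC(C)(C)C)c(OCc2ccccc2)c1OCc1ccccc1 | intermediate
25 | dimethyl (1-diazo-2-oxopropyl)phosphonate | COP(=O)(OC)C(=[N+]=[N-])C(C)=O | starting material
26 | (2S,3S,6R)-2-[(S)-5-(benzyloxy)-4-methylpentyl]-3-ethynyl-6-Th-heptan-1-ol | OC[C@@H](CCC[C@H](C)COCc1ccccc1)[C@@H](C#C)CC[C@@H](C)c1sc(C(=O)OC(C)(C)C)c(OCc2ccccc2)c1OCc1ccccc1 | intermediate
27 | (2S,3S,6R)-2-[(S)-5-(benzyloxy)-4-methylpentyl]-3-ethynyl-6-Th-heptyl acetate | CC(=O)OC[C@@H](CCC[C@H](C)COCc1ccccc1)[C@@H](C#C)CC[C@@H](C)c1sc(C(=O)OC(C)(C)C)c(OCc2ccccc2)c1OCc1ccccc1 | intermediate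
28 | thiophene 1,1-dioxide of 27 (key-step precursor; C1 R, C4 S, C11 S, C15 S) | CC(=O)OC[C@@H](CCC[C@H](C)COCc1ccccc1)[C@@H](C#C)CC[C@@H](C)C1=C(OCc2ccccc2)C(OCc2ccccc2)=C(C(=O)OC(C)(C)C)S1(=O)=O | intermediate
29 | bridged 7-thiabicyclo[2.2.1]hepta-2,5-diene 7,7-dioxide cycloadduct (bridgeheads C8a and C6, configuration there not defined and lost on SO2 extrusion; ring B closed) | CC(=O)OC[C@@H](CCC[C@H](C)COCc1ccccc1)[C@@H]1CC[C@@H](C)C23C1=CC(C(=O)OC(C)(C)C)(C(OCc1ccccc1)=C2OCc1ccccc1)S3(=O)=O | intermediate
30 | tert-butyl (5R,8S)-8-[(2S,6S)-1-acetoxy-7-(benzyloxy)-6-methylheptan-2-yl]-3,4-bis(benzyloxy)-5-methyl-5,6,7,8-tetrahydronaphthalene-2-carboxylate | CC(=O)OC[C@@H](CCC[C@H](C)COCc1ccccc1)[C@@H]1CC[C@@H](C)c2c1cc(C(=O)OC(C)(C)C)c(OCc1ccccc1)c2OCc1ccccc1 | intermediate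
31 | (5R,8S)-8-[(2S,6S)-1-acetoxy-7-(benzyloxy)-6-methylheptan-2-yl]-3,4-bis(benzyloxy)-5-methyl-5,6,7,8-tetrahydronaphthalene-2-carboxylic acid | CC(=O)OC[C@@H](CCC[C@H](C)COCc1ccccc1)[C@@H]1CC[C@@H](C)c2c1cc(C(=O)O)c(OCc1ccccc1)c2OCc1ccccc1 | intermediate
32 | (5R,8S)-8-[(2S,6S)-1-acetoxy-7-hydroxy-6-methylheptan-2-yl]-3,4-dihydroxy-5-methyl-5,6,7,8-tetrahydronaphthalene-2-carboxylic acid (CNP0191669.1) | CC(=O)OC[C@@H](CCC[C@H](C)CO)[C@@H]1CC[C@@H](C)c2c1cc(C(=O)O)c(O)c2O | target

**Step count**

Total: 20 steps. Longest linear sequence: 15 steps (steps 1–7, then 13–20); the lactone branch (steps 8–12) has 5 steps.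

**Steps most likely to fail**

Step 18 (key cycloaddition). The unactivated alkyne may add too slowly to the doubly oxygenated diene. The sulfone would then be consumed first by a 1,5-hydrogen shift from C1 to an exocyclic alkylidene sulfolene, or by intermolecular dimerisation. The fallback changes the dienophile and aromatises afterwards. It sets out from sulfone 28. Semi-hydrogenation of the alkyne (H2, Pd/CaCO3 poisoned with Pb(OAc)2, quinoline, EtOAc) should give the vinyl sulfone F1. The terminal alkene is the better partner for an electron-poor diene, so heating F1 in toluene should give, after loss of SO2, the 4a,5-dihydro tetralin (cyclohexa-1,3-diene) F2. Dehydrogenation of F2 with DDQ in benzene at room temperature comes back to the route at 30.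

Step 17 (oxidation at sulfur). Oxygen may be transferred to the electron-rich ring carbons (ipso attack at C8a or C6 and ring opening) instead of to sulfur, or the benzylic CH2 groups may be oxidised slowly. The fallback stops at the lower oxidation level and uses it as the diene. It sets out from acetate 27. Treatment with mCPBA and BF3·OEt2 in CH2Cl2 at −20 °C should give the thiophene 1-oxide F3, in which complexation of the sulfoxide oxygen by BF3 holds back the second oxidation. Thiophene S-oxides are more reactive dienes than the dioxides and add to alkynes with loss of SO. On warming, F3 should therefore cyclise onto the C4 ethynyl group and return to the route directly at 30.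

Step 5 (conjugate methylation). Addition may be slow or poorly face-selective because the 3-benzyloxy group crowds the β-carbon and the ring donates into the enethioate; 1,2-addition may then compete. The fallback replaces catalyst control by auxiliary control. It sets out from aldehyde 7. Knoevenagel–Doebner condensation with malonic acid (pyridine, piperidine, 80 °C) should give the (E)-acrylic acid F4. Mixed-anhydride coupling (t-BuCOCl, Et3N, LiCl, THF) with (R)-4-phenyloxazolidin-2-one should give the enoyl imide F5. MeMgBr with CuBr·SMe2 in THF at −20 °C should add methyl anti to the phenyl group of the magnesium-chelated s-cis imide and give the (R)-configured adduct F6. LiBH4 then removes the auxiliary and comes back to the route at alcohol 11.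

Further compounds
F1 | step 18 | vinyl analogue of sulfone 28 (C4 ethenyl in place of ethynyl, other centres as in 28) | CC(=O)OC[C@@H](CCC[C@H](C)COCc1ccccc1)[C@@H](C=C)CC[C@@H](C)C1=C(OCc2ccccc2)C(OCc2ccccc2)=C(C(=O)OC(C)(C)C)S1(=O)=O
F2 | step 18 | 4a,5-dihydro derivative of 30 (cyclohexa-1,3-diene C8a=C8–C7=C6, C4a configuration not defined) | CC(=O)OC[C@@H](CCC[C@H](C)COCc1ccccc1)[C@@H]1CC[C@@H](C)C2=C(OCc3ccccc3)C(OCc3ccccc3)=C(C(=O)OC(C)(C)C)CC12
F3 | step 17 | thiophene 1-oxide of 27 | CC(=O)OC[C@@H](CCC[C@H](C)COCc1ccccc1)[C@@H](C#C)CC[C@@H](C)C1=C(OCc2ccccc2)C(OCc2ccccc2)=C(C(=O)OC(C)(C)C)S1=O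
F4 | step 5 | (E)-3-[3,4-bis(benzyloxy)-5-(tert-butoxycarbonyl)thiophen-2-yl]acrylic acid | OC(=O)/C=C/c1sc(C(=O)OC(C)(C)C)c(OCc2ccccc2)c1OCc1ccccc1
F5 | step 5 | (R)-3-[(E)-3-Th-acryloyl]-4-phenyloxazolidin-2-one | O=C(/C=C/c1sc(C(=O)OC(C)(C)C)c(OCc2ccccc2)c1OCc1ccccc1)N1C(=O)OC[C@H]1c1ccccc1
F6 | step 5 | (R)-3-[(R)-3-Th-butanoyl]-4-phenyloxazolidin-2-one | C[C@H](CC(=O)N1C(=O)OC[C@H]1c1ccccc1)c1sc(C(=O)OC(C)(C)C)c(OCc2ccccc2)c1OCc1ccccc1
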